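The numbers in the tables were generated by integration with constants of no real substance.

**The question.** The over-reaction product is what you must estimate at the end of each flask.

| flask | electrophile | nucleophile | free base | protic impurity | temperature | remark | time |
|---|---|---|---|---|---|---|---|
| Monday's | 0.30 M | 0.90 equiv | 0.50 equiv | 0.090 M | −25 °C | run made earlier |  |
| Tuesday's | 0.30 M | 0.45 equiv | 0.50 equiv | 0.090 M | −14 °C | run made earlier |  |
| Friday's | 0.30 M | 1.8 equiv | 0.50 equiv | 0.090 M | −25 °C | run made earlier |  |
| east | 0.30 M | 0.900 equiv | 0.500 equiv (fed, over 30 h) | 0.0900 M | −20 °C | all else is in the flask from the start; the feed brings no volume worth counting | 50 h |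
| south-west | 0.30 M (in portions, 5, over 30 h) | 0.900 equiv | 0.500 equiv | 0.0900 M | −20 °C | first portion at the start, last at 30 h | 50 h |
| south-east | 0.30 M (fed, over 30 h) | 0.900 equiv | 0.500 equiv | 0.0900 M |  | the addition at −50 °C, then warmed to −20 °C; the feed brings no volume worth counting | 50 h |
| south | 0.30 M | 0.900 equiv | 0.500 equiv | 0.0900 M | −20 °C | everything together at the start | 50 h |
| north | 0.30 M | 0.900 equiv | 0.500 equiv | 0.0900 M |  | everything together at the start at −50 °C, warmed to −20 °C at 30 h | 50 h |

- the flask that comes out highest in amount of over-reaction product, in percent of the electrophile charged; "all alike" if 1.5 percentage points covers them all (east / south-west / south-east / south / north / all alike)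
- amount of over-reaction product at the end, in percent of the electrophile charged, east
- amount of over-reaction product at the end, in percent of the electrophile charged, south-west
- amount of over-reaction product at the end, in percent of the electrophile charged, south-east
- amount of over-reaction product at the end, in percent of the electrophile charged, south
- amount of over-reaction product at the end, in percent of the electrophile charged, north

| run | time / h | over-reaction product / % | target / % |
|---|---|---|---|
| Monday's | 2.50 | 1 | 29 |
| Monday's | 5.00 | 1 | 44 |
| Monday's | 8.00 | 1 | 48 |
| Monday's | 15.0 | 6 | 53 |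
| Monday's | 30.0 | 4 | 56 |
| Tuesday's | 2.50 | 3 | 30 |
| Tuesday's | 5.00 | 1 | 34 |
| Tuesday's | 8.00 | 4 | 37 |
| Tuesday's | 15.0 | 9 | 32 |
| Tuesday's | 30.0 | 8 | 32 |
| Friday's | 2.50 | 1 | 55 |
| Friday's | 8.00 | 8 | 74 |
| Friday's | 15.0 | 8 | 78 |
| Friday's | 20.0 | 12 | 82 |
| Friday's | 30.0 | 16 | 78 |

(scatter of a reading: 2 percentage points)

- the numbers in the tables scatter with a standard deviation of 2 percentage points

**The share.** Take the over-reaction share, a selectivity: c(over-reaction product) divided by the sum of c(over-reaction product) and c(target). This share still moves with time: in Friday's run it reads 1.79% at 2.50 h and 17.0% at 30.0 h. To tighten the bounds and soften the scatter of 2 points, average the last two readings of a run.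

**The floor.** Monday's run has the charges of these flasks, but it is colder at −25 °C against −20 °C and shorter. Its share reads 8.40%. Its coupled electrophile, target plus over-reaction product, reads 59.5%. Together they give a floor of 5.00%. For south-east and north, which pass 30 h at −50 °C, this floor is only a guess.

**The ceiling.** Tuesday's run is warmer at −14 °C, with half the nucleophile. Its share, my ceiling share, reads 21.0%. On Monday's coupled amount this gives 12.5%. But your flasks run 50 h, against 30.0 h for Tuesday's, so this ceiling is reckoned, not proven.

**The forecast.** It gives 9.5% for east, 8.5% for south-west, 5% for south-east, 12% for south and 5.5% for north, and it names south as highest. Its ground is this: “End amount therefore tracks the time spent holding target.” Its south-east value stands at my floor, and its south value lies below my ceiling.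

**The result.** South-west comes out highest at 11.7%, while south gives 7.47%, south-east 6.40%, north 6.44% and east 5.05%. East stays above the floor, and south-west stays below the ceiling.

    electrophile + nucleophile → acid set free + target (k = 1.70 M⁻¹ h⁻¹, Ea = 65.0 kJ mol⁻¹)
    nucleophile + acid set free ⇌ protonated nucleophile, settled at all times (K = 4300 M⁻¹, ΔH = −51.0 kJ mol⁻¹)
    acid set free + free base ⇌ salt of the base, settled at all times (K = 3700 M⁻¹, ΔH = −7.00 kJ mol⁻¹)
    free base + target → over-reaction product (k = 0.230 M⁻¹ h⁻¹, Ea = 68.0 kJ mol⁻¹)
    protic impurity + free base → quenched reagent (k = 0.170 M⁻¹ h⁻¹, Ea = 72.0 kJ mol⁻¹)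
    (constants at −20 °C)

**The neighbour.** Take east again, but with 2.20 equiv of nucleophile. At the end this neighbour has 0% of its electrophile left, so its coupled amount is the whole charge. The ceiling share then allows 21.0% of over-reaction product. The neighbour holds 23.5%.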